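**Strategy.** Everything rests on growing the oxolane ring O–C6–C5–C4–C3 of the 7-oxabicyclo[2.2.1]heptane end group (carotenoid numbering) out of an oxirane. The precursor is a cyclohex-3-ene oxide: the Sharpless-derived C5–C6 epoxide of silylated safranol. Mercuration of C3=C4 lets the epoxide oxygen bridge transannularly to C3; water opens the epoxonium at C5 with inversion and NaBH4 removes mercury. One operation thus expands the three-membered ring to the five-membered one, closes the bicycle and relays the catalyst-set C5/C6 configuration to C3 and C5. It exploits the anti relation of the O bridge and the C5 hydroxyl. Suzuki, aldol–elimination and Wittig steps join this unit to a butenolide, a C12 dialdehyde and the diol ring.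

Key step: step 4

Remark: ring carbons are numbered as in carotenoids (C1 gem-dimethyl, C5 ring methyl, C6 carries the side chain; primed numbers for the dihydroxycyclohexene ring); compounds 1, 17, 20 and 24 are taken as commercial.

**Step 1**
Reactants: 1 safranal (2,6,6-trimethylcyclohexa-1,3-diene-1-carbaldehyde)
Product: 2 safranol, (2,6,6-trimethylcyclohexa-1,3-dien-1-yl)methanol
Conditions: NaBH4, MeOH, 0 °C
Reagents that add atoms: none
Why: Borohydride 1,2-reduction of the conjugated aldehyde should give the dienyl carbinol without touching the diene; no stereocentre is formed.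

**Step 2**
Reactants: 2 safranol
Product: 3 [(1S,6S)-1,5,5-trimethyl-7-oxabicyclo[4.1.0]hept-2-en-6-yl]methanol
Conditions: Ti(OiPr)4 (0.1 equiv), L-(+)-diethyl tartrate (0.12 equiv), t-BuOOH (decane), 4 Å MS, CH2Cl2, −20 °C
Reagents that add atoms: tert-butyl hydroperoxide CC(C)(C)OO
Why: Sharpless asymmetric epoxidation should oxidise only the allylic tetrasubstituted C5=C6 bond, the L-(+)-tartrate delivering oxygen to the face that makes C5 and C6 both S, while the non-allylic C3=C4 bond is left intact.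

**Step 3**
Reactants: 3 epoxy alcohol
Product: 4 tert-butyl{[(1S,6S)-1,5,5-trimethyl-7-oxabicyclo[4.1.0]hept-2-en-6-yl]methoxy}diphenylsilane
Conditions: TBDPSCl, imidazole, DMF, 0 °C to rt
Reagents that add atoms: tert-butyl(chloro)diphenylsilane CC(C)(C)[Si](Cl)(c1ccccc1)c1ccccc1
Why: Imidazole-promoted silylation of the primary alcohol should proceed under non-acidic conditions that spare the allylic oxirane, and the bulky silyl ether is a poor internal nucleophile for step 4.

**Step 4**
Reactants: 4 silylated vinyl epoxide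
Product: 6 (1S,2R,4S)-1-[(tert-butyldiphenylsilyloxy)methyl]-2,6,6-trimethyl-7-oxabicyclo[2.2.1]heptan-2-ol, via organomercury acetate 5 (not isolated)
Conditions: Hg(OAc)2 (1.1 equiv), THF–H2O (1:1), 0 °C to rt; then 3 M NaOH, NaBH4, 0 °C
Reagents that add atoms: water O
Why: Proposed new method: reversible anti-mercuration of C3=C4 places mercury on the face opposite the oxirane, and the oxirane oxygen on C6 then attacks C3 transannularly through a boat (5-exo with respect to the O–C6–C1–C2–C3 tether, anti to mercury) to give a tricyclic epoxonium ion with oxygen bonded to C3, C5 and C6. Water opens this ion by backside attack at the tertiary C5, so the oxirane O–C5–C6 becomes the oxolane O–C6–C5–C4–C3 by net insertion of C4–C3 into its O–C5 bond, and NaBH4 then replaces mercury on C4 by hydrogen. The closest known reaction types are intramolecular alkoxymercuration–demercuration and the halonium- or selenonium-triggered ring expansion of epoxy alkenes through bicyclic epoxonium ions, including the transannular case of cyclooctadiene monoepoxide. C3 is set because the tethered oxygen can reach it only from its own face (substrate control from C6, fixed in step 2), and C5 is inverted by the SN2 opening, which puts the new hydroxyl anti to the oxygen bridge. The step needs mercuration anti to the oxirane (electrophiles prefer the face away from the allylic oxygen, and only that mercurinium ion can be captured internally), O–C5 rather than O–C6 cleavage (only O–C5 cleavage releases both the three- and the four-membered ring, whereas C6 is neopentylic and its cleavage would leave an oxetane), and a silent primary oxygen (secured by the TBDPS group).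

**Step 5**
Reactants: 6 bicyclic silyl ether
Product: 7 (1S,2R,4S)-1-(hydroxymethyl)-2,6,6-trimethyl-7-oxabicyclo[2.2.1]heptan-2-ol
Conditions: TBAF, THF, rt
Reagents that add atoms: none
Why: Fluoride-mediated desilylation should free the primary alcohol while the bicyclic ether and the tertiary alcohol are inert.

**Step 6**
Reactants: 7 diol
Product: 8 (1R,2R,4S)-2-hydroxy-2,6,6-trimethyl-7-oxabicyclo[2.2.1]heptane-1-carbaldehyde
Conditions: Dess–Martin periodinane, CH2Cl2, 0 °C to rt
Reagents that add atoms: none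
Why: Dess–Martin oxidation should convert only the primary alcohol, since the tertiary alcohol cannot be oxidised and the bridgehead aldehyde cannot enolise or epimerise.

**Step 7**
Reactants: 8 bridgehead aldehyde
Product: 9 (1R,2R,4S)-2,6,6-trimethyl-1-[(E)-2-(4,4,5,5-tetramethyl-1,3,2-dioxaborolan-2-yl)ethenyl]-7-oxabicyclo[2.2.1]heptan-2-ol
Conditions: CrCl2 (8 equiv), Cl2CHB(pin) (2 equiv), LiI (4 equiv), THF, rt
Reagents that add atoms: 2-(dichloromethyl)-4,4,5,5-tetramethyl-1,3,2-dioxaborolane ClC(Cl)B1OC(C)(C)C(C)(C)O1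
Why: Takai–Utimoto boron olefination should add the geminal dichromium reagent to the aldehyde and eliminate to the (E)-alkenylboronate, with the free tertiary alcohol tolerated.

**Step 8**
Reactants: 2 safranol
Product: 10 [(1R,6R)-1,5,5-trimethyl-7-oxabicyclo[4.1.0]hept-2-en-6-yl]methanol
Conditions: Ti(OiPr)4 (0.1 equiv), D-(−)-diethyl tartrate (0.12 equiv), t-BuOOH (decane), 4 Å MS, CH2Cl2, −20 °C
Reagents that add atoms: tert-butyl hydroperoxide CC(C)(C)OO
Why: Sharpless asymmetric epoxidation with the enantiomeric tartrate should give the mirror-image oxirane, used here as a temporary stereocontrol element and protecting group for the C5'=C6' alkene.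

**Step 9**
Reactants: 10 ent-epoxy alcohol
Product: 11 (1R,2S,3S,6R)-6-(hydroxymethyl)-1,5,5-trimethyl-7-oxabicyclo[4.1.0]heptane-2,3-diol
Conditions: OsO4 (2 mol %), N-methylmorpholine N-oxide, acetone–H2O, 0 °C to rt
Reagents that add atoms: osmium tetroxide O=[Os](=O)(=O)=O (catalytic oxygen carrier); N-methylmorpholine N-oxide C[N+]1([O-])CCOCC1; water O
Why: Upjohn cis-dihydroxylation should add suprafacially to the only remaining alkene from the face anti to the allylic oxirane oxygen (as with cyclohexadiene monoepoxides), which sets C3' and C4' as the cis-diol of the target.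

**Step 10**
Reactants: 11 epoxy triol
Product: 12 (1R,2S,3S,6R)-2,3-bis(tert-butyldimethylsilyloxy)-6-[(tert-butyldimethylsilyloxy)methyl]-1,5,5-trimethyl-7-oxabicyclo[4.1.0]heptane
Conditions: TBSOTf (3.5 equiv), 2,6-lutidine, CH2Cl2, −78 °C to 0 °C
Reagents that add atoms: tert-butyldimethylsilyl trifluoromethanesulfonate CC(C)(C)[Si](C)(C)OS(=O)(=O)C(F)(F)F
Why: Silyl triflate silylation should cap all three hydroxyls, including the hindered C4' one, at a temperature where silylation outpaces Lewis-acid opening of the oxirane.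

**Step 11**
Reactants: 12 tris-silyl epoxide
Product: 13 (3R,4S)-3,4-bis(tert-butyldimethylsilyloxy)-1-[(tert-butyldimethylsilyloxy)methyl]-2,6,6-trimethylcyclohex-1-ene
Conditions: WCl6 (3 equiv), n-BuLi (6 equiv), THF, −78 °C to rt; then 12, rt
Reagents that add atoms: none
Why: Epoxide deoxygenation with the lower-valent tungsten chloride made from WCl6 and n-BuLi, a reagent suited to tetrasubstituted oxiranes, should return the C5'=C6' alkene and leave the two carbinol stereocentres and the silyl ethers untouched.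

**Step 12**
Reactants: 13 tris-silyl ether
Product: 14 [(3R,4S)-3,4-bis(tert-butyldimethylsilyloxy)-2,6,6-trimethylcyclohex-1-en-1-yl]methanol
Conditions: HF·pyridine, pyridine, THF, 0 °C
Reagents that add atoms: none
Why: Buffered HF·pyridine should cleave the least hindered primary silyl ether selectively over the two secondary ones.

**Step 13**
Reactants: 14 allylic alcohol
Product: 16 {[(3R,4S)-3,4-bis(tert-butyldimethylsilyloxy)-2,6,6-trimethylcyclohex-1-en-1-yl]methyl}triphenylphosphonium bromide, via allylic bromide 15 (not isolated)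
Conditions: CBr4, PPh3, CH2Cl2, 0 °C; then PPh3, toluene, rt
Reagents that add atoms: tetrabromomethane BrC(Br)(Br)Br; triphenylphosphine c1ccc(cc1)P(c1ccccc1)c1ccccc1
Why: Appel bromination of the primary allylic alcohol under neutral conditions followed by SN2 quaternisation of triphenylphosphine should give the cyclogeranyl-type Wittig salt without ionising the allylic C4' silyl ether.

**Step 14**
Reactants: 17 dimethyl (2E,4E)-hexa-2,4-dienedioate
Product: 18 (2E,4E)-hexa-2,4-diene-1,6-diol
Conditions: i-Bu2AlH (DIBAL-H, 4.4 equiv), CH2Cl2, −78 °C to 0 °C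
Reagents that add atoms: none
Why: DIBAL-H should reduce both conjugated esters to allylic alcohols by 1,2-hydride delivery without touching the diene geometry.

**Step 15**
Reactants: 18 dienediol
Product: 19 (2E,4E)-hexa-2,4-dienedial
Conditions: activated MnO2, CH2Cl2, rt
Reagents that add atoms: none
Why: MnO2 oxidises allylic alcohols selectively and should give the conjugated dialdehyde with the (E,E) geometry retained.

**Step 16**
Reactants: 19 dienedial; 20 2-(triphenylphosphoranylidene)propanal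
Product: 21 (2E,4E,6E,8E)-2,9-dimethyldeca-2,4,6,8-tetraenedial
Conditions: 20 (2.3 equiv), toluene, 80 °C, dark
Reagents that add atoms: none
Why: A twofold Wittig reaction with the stabilised ylide should be E-selective and should stop at the product, whose α-methyl enal termini are less electrophilic than those of 19.

**Step 17**
Reactants: 16 phosphonium salt; 21 C12 dialdehyde
Product: 23 (2E,4E,6E,8E,10E)-11-[(3R,4S)-3,4-bis(tert-butyldimethylsilyloxy)-2,6,6-trimethylcyclohex-1-en-1-yl]-2,9-dimethylundeca-2,4,6,8,10-pentaenal, via phosphorus ylide 22 (not isolated)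
Conditions: n-BuLi (1.0 equiv), THF, −78 °C; then 21 (3 equiv), −78 °C to 0 °C, dark
Reagents that add atoms: none
Why: Wittig olefination of the hindered cyclogeranyl ylide with one terminus of the symmetrical dialdehyde (used in excess and recovered) should form C7'=C8' with E geometry, because the Z isomer is congested by the ring methyls, and the low temperature should suppress loss of the C4' silyloxy group from the ylide.

**Step 18**
Reactants: 23 polyenal; 24 3-bromofuran-2(5H)-one
Product: 27 (5Z)-3-bromo-5-[(2E,4E,6E,8E,10E)-11-[(3R,4S)-3,4-bis(tert-butyldimethylsilyloxy)-2,6,6-trimethylcyclohex-1-en-1-yl]-2,9-dimethylundeca-2,4,6,8,10-pentaenylidene]furan-2(5H)-one, via 3-bromo-2-silyloxyfuran 25 (not isolated), via silylated aldol adduct 26 (not isolated)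
Conditions: 24 (1.3 equiv), TBSOTf, i-Pr2NEt, CH2Cl2, −78 °C to rt; then DBU, rt
Reagents that add atoms: none
Why: A one-pot vinylogous Mukaiyama aldol addition of the silyloxyfuran formed in the flask, followed by DBU-mediated elimination of silanol, should give the thermodynamically favoured (Z)-γ-ylidenebutenolide with the α-bromide retained.

**Step 19**
Reactants: 27 bromo ylidenebutenolide; 9 alkenylboronate
Product: 28 (5Z)-5-[(2E,4E,6E,8E,10E)-11-[(3R,4S)-3,4-bis(tert-butyldimethylsilyloxy)-2,6,6-trimethylcyclohex-1-en-1-yl]-2,9-dimethylundeca-2,4,6,8,10-pentaenylidene]-3-[(E)-2-[(1R,2R,4S)-2-hydroxy-2,6,6-trimethyl-7-oxabicyclo[2.2.1]heptan-1-yl]ethenyl]furan-2(5H)-one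
Conditions: 9 (1.5 equiv), PdCl2(MeCN)2 (5 mol %), AsPh3, Ag2O, THF–H2O (8:1), rt, dark
Reagents that add atoms: none
Why: Suzuki–Miyaura coupling of the electron-poor α-bromobutenolide with the (E)-alkenylboronate should proceed with retention of both alkene geometries, silver oxide allowing transmetalation at room temperature without hydrolysing the lactone.

**Step 20**
Reactants: 28 bis-silyl ether
Product: 29 CNP0216838.1 (target)
Conditions: HF·pyridine, pyridine, THF, 0 °C to rt, dark
Reagents that add atoms: none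
Why: Buffered fluoride desilylation should free the two secondary hydroxyls without acid ionisation of the allylic C4' oxygen or opening of the lactone.

**Compound list**

1 | safranal, 2,6,6-trimethylcyclohexa-1,3-diene-1-carbaldehyde | O=CC1=C(C)C=CCC1(C)C | starting material
2 | safranol, (2,6,6-trimethylcyclohexa-1,3-dien-1-yl)methanol | OCC1=C(C)C=CCC1(C)C | intermediate
3 | [(1S,6S)-1,5,5-trimethyl-7-oxabicyclo[4.1.0]hept-2-en-6-yl]methanol | OC[C@]12O[C@@]1(C)C=CCC2(C)C | intermediate
4 | tert-butyl{[(1S,6S)-1,5,5-trimethyl-7-oxabicyclo[4.1.0]hept-2-en-6-yl]methoxy}diphenylsilane | CC(C)(C)[Si](OC[C@]12O[C@@]1(C)C=CCC2(C)C)(c1ccccc1)c1ccccc1 | intermediate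
5 | [(1S,2S,3R,4S)-1-[(tert-butyldiphenylsilyloxy)methyl]-2-hydroxy-2,6,6-trimethyl-7-oxabicyclo[2.2.1]heptan-3-yl]mercury acetate (mercury anti to the oxygen bridge) | CC(C)(C)[Si](OC[C@@]12O[C@@H](CC1(C)C)[C@@H]([Hg]OC(C)=O)[C@@]2(C)O)(c1ccccc1)c1ccccc1 | intermediate
6 | (1S,2R,4S)-1-[(tert-butyldiphenylsilyloxy)methyl]-2,6,6-trimethyl-7-oxabicyclo[2.2.1]heptan-2-ol | CC(C)(C)[Si](OC[C@@]12O[C@@H](CC1(C)C)C[C@@]2(C)O)(c1ccccc1)c1ccccc1 | intermediate
7 | (1S,2R,4S)-1-(hydroxymethyl)-2,6,6-trimethyl-7-oxabicyclo[2.2.1]heptan-2-ol | OC[C@@]12O[C@@H](CC1(C)C)C[C@@]2(C)O | intermediate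
8 | (1R,2R,4S)-2-hydroxy-2,6,6-trimethyl-7-oxabicyclo[2.2.1]heptane-1-carbaldehyde | O=C[C@@]12O[C@@H](CC1(C)C)C[C@@]2(C)O | intermediate
9 | (1R,2R,4S)-2,6,6-trimethyl-1-[(E)-2-(4,4,5,5-tetramethyl-1,3,2-dioxaborolan-2-yl)ethenyl]-7-oxabicyclo[2.2.1]heptan-2-ol | CC1(C)OB(/C=C/[C@@]23O[C@@H](CC2(C)C)C[C@@]3(C)O)OC1(C)C | intermediate
10 | [(1R,6R)-1,5,5-trimethyl-7-oxabicyclo[4.1.0]hept-2-en-6-yl]methanol | OC[C@@]12O[C@]1(C)C=CCC2(C)C | intermediate
11 | (1R,2S,3S,6R)-6-(hydroxymethyl)-1,5,5-trimethyl-7-oxabicyclo[4.1.0]heptane-2,3-diol | OC[C@@]12O[C@]1(C)[C@@H](O)[C@@H](O)CC2(C)C | intermediate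
12 | (1R,2S,3S,6R)-2,3-bis(tert-butyldimethylsilyloxy)-6-[(tert-butyldimethylsilyloxy)methyl]-1,5,5-trimethyl-7-oxabicyclo[4.1.0]heptane | CC(C)(C)[Si](C)(C)OC[C@@]12O[C@]1(C)[C@@H](O[Si](C)(C)C(C)(C)C)[C@@H](O[Si](C)(C)C(C)(C)C)CC2(C)C | intermediate
13 | (3R,4S)-3,4-bis(tert-butyldimethylsilyloxy)-1-[(tert-butyldimethylsilyloxy)methyl]-2,6,6-trimethylcyclohex-1-ene | CC(C)(C)[Si](C)(C)OCC1=C(C)[C@@H](O[Si](C)(C)C(C)(C)C)[C@@H](O[Si](C)(C)C(C)(C)C)CC1(C)C | intermediate
14 | [(3R,4S)-3,4-bis(tert-butyldimethylsilyloxy)-2,6,6-trimethylcyclohex-1-en-1-yl]methanol | OCC1=C(C)[C@@H](O[Si](C)(C)C(C)(C)C)[C@@H](O[Si](C)(C)C(C)(C)C)CC1(C)C | intermediate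
15 | (3R,4S)-1-(bromomethyl)-3,4-bis(tert-butyldimethylsilyloxy)-2,6,6-trimethylcyclohex-1-ene | BrCC1=C(C)[C@@H](O[Si](C)(C)C(C)(C)C)[C@@H](O[Si](C)(C)C(C)(C)C)CC1(C)C | intermediate
16 | {[(3R,4S)-3,4-bis(tert-butyldimethylsilyloxy)-2,6,6-trimethylcyclohex-1-en-1-yl]methyl}triphenylphosphonium bromide | [Br-].CC1=C(C[P+](c2ccccc2)(c2ccccc2)c2ccccc2)C(C)(C)C[C@H](O[Si](C)(C)C(C)(C)C)[C@@H]1O[Si](C)(C)C(C)(C)C | intermediate
17 | dimethyl (2E,4E)-hexa-2,4-dienedioate | COC(=O)/C=C/C=C/C(=O)OC | starting material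
18 | (2E,4E)-hexa-2,4-diene-1,6-diol | OC/C=C/C=C/CO | intermediate
19 | (2E,4E)-hexa-2,4-dienedial | O=C/C=C/C=C/C=O | intermediate
20 | 2-(triphenylphosphoranylidene)propanal | CC(C=O)=P(c1ccccc1)(c1ccccc1)c1ccccc1 | starting material
21 | (2E,4E,6E,8E)-2,9-dimethyldeca-2,4,6,8-tetraenedial | O=C/C(C)=C/C=C/C=C/C=C(C)/C=O | intermediate
22 | ylide of 16, {[(3R,4S)-3,4-bis(tert-butyldimethylsilyloxy)-2,6,6-trimethylcyclohex-1-en-1-yl]methylidene}triphenylphosphorane | CC1=C(C=P(c2ccccc2)(c2ccccc2)c2ccccc2)C(C)(C)C[C@H](O[Si](C)(C)C(C)(C)C)[C@@H]1O[Si](C)(C)C(C)(C)C | intermediate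
23 | (2E,4E,6E,8E,10E)-11-[(3R,4S)-3,4-bis(tert-butyldimethylsilyloxy)-2,6,6-trimethylcyclohex-1-en-1-yl]-2,9-dimethylundeca-2,4,6,8,10-pentaenal | CC1=C(/C=C/C(C)=C/C=C/C=C/C=C(C)/C=O)C(C)(C)C[C@H](O[Si](C)(C)C(C)(C)C)[C@@H]1O[Si](C)(C)C(C)(C)C | intermediate
24 | 3-bromofuran-2(5H)-one | O=C1OCC=C1Br | starting material
25 | [(3-bromofuran-2-yl)oxy](tert-butyl)dimethylsilane | CC(C)(C)[Si](C)(C)Oc1occc1Br | intermediate
26 | 3-bromo-5-[(2E,4E,6E,8E,10E)-1-(tert-butyldimethylsilyloxy)-11-[(3R,4S)-3,4-bis(tert-butyldimethylsilyloxy)-2,6,6-trimethylcyclohex-1-en-1-yl]-2,9-dimethylundeca-2,4,6,8,10-pentaen-1-yl]furan-2(5H)-one (both new sp3 centres unassigned, diastereomer mixture) | CC1=C(/C=C/C(C)=C/C=C/C=C/C=C(C)/C(O[Si](C)(C)C(C)(C)C)C2OC(=O)C(Br)=C2)C(C)(C)C[C@H](O[Si](C)(C)C(C)(C)C)[C@@H]1O[Si](C)(C)C(C)(C)C | intermediate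
27 | (5Z)-3-bromo-5-[(2E,4E,6E,8E,10E)-11-[(3R,4S)-3,4-bis(tert-butyldimethylsilyloxy)-2,6,6-trimethylcyclohex-1-en-1-yl]-2,9-dimethylundeca-2,4,6,8,10-pentaenylidene]furan-2(5H)-one | CC1=C(/C=C/C(C)=C/C=C/C=C/C=C(C)/C=C2C=C(Br)C(=O)O/2)C(C)(C)C[C@H](O[Si](C)(C)C(C)(C)C)[C@@H]1O[Si](C)(C)C(C)(C)C | intermediate
28 | (5Z)-5-[(2E,4E,6E,8E,10E)-11-[(3R,4S)-3,4-bis(tert-butyldimethylsilyloxy)-2,6,6-trimethylcyclohex-1-en-1-yl]-2,9-dimethylundeca-2,4,6,8,10-pentaenylidene]-3-[(E)-2-[(1R,2R,4S)-2-hydroxy-2,6,6-trimethyl-7-oxabicyclo[2.2.1]heptan-1-yl]ethenyl]furan-2(5H)-one | CC1=C(/C=C/C(C)=C/C=C/C=C/C=C(C)/C=C2C=C(/C=C/[C@@]34O[C@@H](CC3(C)C)C[C@@]4(C)O)C(=O)O/2)C(C)(C)C[C@H](O[Si](C)(C)C(C)(C)C)[C@@H]1O[Si](C)(C)C(C)(C)C | intermediate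
29 | CNP0216838.1, (5Z)-5-[(2E,4E,6E,8E,10E)-11-[(3R,4S)-3,4-dihydroxy-2,6,6-trimethylcyclohex-1-en-1-yl]-2,9-dimethylundeca-2,4,6,8,10-pentaenylidene]-3-[(E)-2-[(1R,2R,4S)-2-hydroxy-2,6,6-trimethyl-7-oxabicyclo[2.2.1]heptan-1-yl]ethenyl]furan-2(5H)-one | CC1=C(/C=C/C(C)=C/C=C/C=C/C=C(C)/C=C2C=C(/C=C/[C@@]34O[C@@H](CC3(C)C)C[C@@]4(C)O)C(=O)O/2)C(C)(C)C[C@H](O)[C@@H]1O | target

**Totals.** Total step count: 20. Longest linear sequence: 11 steps (steps 1, 8, 9, 10, 11, 12, 13, 17, 18, 19, 20).

**Steps most likely to fail**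

Step 4 (Proposed new method). What may go wrong: external water may capture the mercurinium ion faster than the oxirane oxygen (plain hydroxymercuration), or the mercury salt may open the allylic oxirane before mercuration takes place. The fallback uses known chemistry, sets out from compound 11 and comes back to the route at compound 6. The primary hydroxyl of 11 would be silylated selectively (TBDPSCl, imidazole, DMF, 0 °C) to give (1R,2S,3S,6R)-6-[(tert-butyldiphenylsilyloxy)methyl]-1,5,5-trimethyl-7-oxabicyclo[4.1.0]heptane-2,3-diol F1. Camphorsulfonic acid in CH2Cl2 should then bring about the acid-catalysed transannular opening of the oxirane at C6 by the C3 hydroxyl that lies anti to it. This is the rearrangement known from 5,6-epoxy-3-hydroxy carotenoid end groups and from the terpinen-4-ol epoxide to 2-hydroxy-1,4-cineole conversion. It should give (1S,2R,3S,4S)-1-[(tert-butyldiphenylsilyloxy)methyl]-2,6,6-trimethyl-7-oxabicyclo[2.2.1]heptane-2,3-diol F2, which has the same bridge and the same C3, C5 and C6 configuration as 6. The surplus secondary hydroxyl would be removed by Barton–McCombie deoxygenation: PhOC(S)Cl, pyridine and DMAP should acylate only the secondary alcohol to give O-[(1S,2R,3S,4S)-1-[(tert-butyldiphenylsilyloxy)methyl]-2-hydroxy-2,6,6-trimethyl-7-oxabicyclo[2.2.1]heptan-3-yl] O-phenyl carbonothioate F3, and Bu3SnH with AIBN in toluene at 80 °C should then give 6.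

Step 11. What may go wrong: oxygen transfer from the crowded tetrasubstituted oxirane to tungsten may be slow, and Lewis-acidic tungsten species may open the oxirane or strip silyl groups. The fallback sets out from compound 12 and comes back to the route at compound 16, so that steps 12 and 13 are replaced as well. HF·pyridine in pyridine and THF at 0 °C should free the primary hydroxyl to give [(1R,2S,3S,6R)-2,3-bis(tert-butyldimethylsilyloxy)-1,5,5-trimethyl-7-oxabicyclo[4.1.0]heptan-6-yl]methanol F4. I2, PPh3 and imidazole should convert it to (1R,2S,3S,6S)-2,3-bis(tert-butyldimethylsilyloxy)-6-(iodomethyl)-1,5,5-trimethyl-7-oxabicyclo[4.1.0]heptane F5. Zinc dust in refluxing ethanol should effect the standard reductive opening of a 2,3-epoxy halide to give (1S,5S,6S)-5,6-bis(tert-butyldimethylsilyloxy)-1,3,3-trimethyl-2-methylidenecyclohexan-1-ol F6. PPh3·HBr in CH2Cl2 should then convert this tertiary allylic alcohol with allylic transposition into phosphonium salt 16, as in the classical preparation of polyene Wittig salts from vinyl carbinols.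

Step 18. What may go wrong: addition to the poorly electrophilic polyenal may be sluggish, the silyl triflate may degrade the polyene, or the elimination may be incompletely Z-selective. The fallback sets out from compound 23 and comes back to the route at compound 27. Ohira–Bestmann homologation (dimethyl (1-diazo-2-oxopropyl)phosphonate, K2CO3, MeOH–THF) should give (3R,4S)-3,4-bis(tert-butyldimethylsilyloxy)-1-[(1E,3E,5E,7E,9E)-3,10-dimethyldodeca-1,3,5,7,9-pentaen-11-yn-1-yl]-2,6,6-trimethylcyclohex-1-ene F7. A tandem Sonogashira coupling and 5-exo-dig lactonisation with (E)-2,3-dibromoprop-2-enoic acid (PdCl2(PPh3)2, CuI, Et3N, MeCN, rt) should couple at the β-bromide, which is cis to the carboxyl group, and close the (Z)-γ-ylidenebutenolide 27 with the α-bromide intact.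

**Further compounds**

F1 | step 4 | (1R,2S,3S,6R)-6-[(tert-butyldiphenylsilyloxy)methyl]-1,5,5-trimethyl-7-oxabicyclo[4.1.0]heptane-2,3-diol | CC(C)(C)[Si](OC[C@@]12O[C@]1(C)[C@@H](O)[C@@H](O)CC2(C)C)(c1ccccc1)c1ccccc1
F2 | step 4 | (1S,2R,3S,4S)-1-[(tert-butyldiphenylsilyloxy)methyl]-2,6,6-trimethyl-7-oxabicyclo[2.2.1]heptane-2,3-diol | CC(C)(C)[Si](OC[C@@]12O[C@@H](CC1(C)C)[C@H](O)[C@@]2(C)O)(c1ccccc1)c1ccccc1
F3 | step 4 | O-[(1S,2R,3S,4S)-1-[(tert-butyldiphenylsilyloxy)methyl]-2-hydroxy-2,6,6-trimethyl-7-oxabicyclo[2.2.1]heptan-3-yl] O-phenyl carbonothioate | CC(C)(C)[Si](OC[C@@]12O[C@@H](CC1(C)C)[C@H](OC(=S)Oc3ccccc3)[C@@]2(C)O)(c1ccccc1)c1ccccc1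
F4 | step 11 | [(1R,2S,3S,6R)-2,3-bis(tert-butyldimethylsilyloxy)-1,5,5-trimethyl-7-oxabicyclo[4.1.0]heptan-6-yl]methanol | OC[C@@]12O[C@]1(C)[C@@H](O[Si](C)(C)C(C)(C)C)[C@@H](O[Si](C)(C)C(C)(C)C)CC2(C)C
F5 | step 11 | (1R,2S,3S,6S)-2,3-bis(tert-butyldimethylsilyloxy)-6-(iodomethyl)-1,5,5-trimethyl-7-oxabicyclo[4.1.0]heptane | IC[C@@]12O[C@]1(C)[C@@H](O[Si](C)(C)C(C)(C)C)[C@@H](O[Si](C)(C)C(C)(C)C)CC2(C)C
F6 | step 11 | (1S,5S,6S)-5,6-bis(tert-butyldimethylsilyloxy)-1,3,3-trimethyl-2-methylidenecyclohexan-1-ol | C=C1C(C)(C)C[C@H](O[Si](C)(C)C(C)(C)C)[C@H](O[Si](C)(C)C(C)(C)C)[C@@]1(C)O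
F7 | step 18 | (3R,4S)-3,4-bis(tert-butyldimethylsilyloxy)-1-[(1E,3E,5E,7E,9E)-3,10-dimethyldodeca-1,3,5,7,9-pentaen-11-yn-1-yl]-2,6,6-trimethylcyclohex-1-ene | CC1=C(/C=C/C(C)=C/C=C/C=C/C=C(C)/C#C)C(C)(C)C[C@H](O[Si](C)(C)C(C)(C)C)[C@@H]1O[Si](C)(C)C(C)(C)C
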